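The labdane core is disconnected at C4–C5 and C9–C10. Ring A (C1–C5, C10) is carried as a 1,2,2-trimethylcyclopentane whose methyl-bearing quaternary carbon (future C10) holds a secondary carbinol (future C5) tethered to a geranate chain. Ionisation of the C5–O bond makes the CMe2 carbon (C4) shift from C10 to C5: the five-membered ring expands to ring A with inversion at C5, and the C10 cation closes ring B onto the C8=C9 alkene, ending as the 7-ene. The step exploits the C4(Me)2–C5(H)–C10(Me) array of ring A, a methine between two quaternary carbons. One carbinol stereocentre, set by CBS reduction, controls C5, C10 and C9.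

Key step: step 6

Remark: labdane numbering is used for the future core atoms. The ring quaternary carbon of 3, 8, 9 and 10 is left racemic on purpose, because it becomes the planar C10 cation in step 6; 9 and 10 are therefore pairs of epimers with one configuration at the carbinol carbon.
Remark: methyl geranate 4 is taken as the pure 2E isomer.

Step 1
Reactants: 1 1-(2-methylcyclopent-1-en-1-yl)ethan-1-one
Product: 3 racemic 1-(1,2,2-trimethylcyclopentyl)ethan-1-one, via lithium enolate 2 (not isolated)
Conditions: Me2CuLi (from MeLi and CuI), Et2O, −20 to 0 °C; then MeI, HMPA, THF, 0 °C to rt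
Reagents that add atoms: lithium dimethylcuprate, [Li+].C[Cu-]C; iodomethane, CI
Why: Conjugate addition of the cuprate to the β,β-disubstituted enone builds the CMe2 carbon and gives the tetrasubstituted enolate 2 regiospecifically, which is C-methylated by the small electrophile MeI (tandem 1,4-addition and enolate alkylation), the racemic outcome being intended.

Step 2
Reactants: 4 methyl (2E)-3,7-dimethylocta-2,6-dienoate (methyl geranate)
Product: 5 methyl (2E,6E)-8-hydroxy-3,7-dimethylocta-2,6-dienoate
Conditions: SeO2 (cat.), t-BuOOH, salicylic acid (cat.), CH2Cl2, rt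
Reagents that add atoms: selenium dioxide, O=[Se]=O (delivers the oxygen); tert-butyl hydroperoxide, CC(C)(C)OO (terminal oxidant and net oxygen source)
Why: SeO2 allylic oxidation (ene reaction, then 2,3-sigmatropic shift) should hydroxylate the E-methyl group of the electron-rich terminal alkene selectively, the conjugated alkene being deactivated.

Step 3
Reactants: 5 methyl (2E,6E)-8-hydroxy-3,7-dimethylocta-2,6-dienoate
Product: 6 methyl (2E,6E)-8-bromo-3,7-dimethylocta-2,6-dienoate
Conditions: CBr4, PPh3, CH2Cl2, 0 °C
Reagents that add atoms: tetrabromomethane, BrC(Br)(Br)Br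
Why: The Appel reaction converts the primary allylic alcohol into the bromide by SN2 displacement under neutral conditions, without allylic transposition or loss of the E geometry.

Step 4
Reactants: 3 racemic 1-(1,2,2-trimethylcyclopentyl)ethan-1-one; 6 methyl (2E,6E)-8-bromo-3,7-dimethylocta-2,6-dienoate
Product: 8 methyl (2E,6E)-3,7-dimethyl-10-oxo-10-(1,2,2-trimethylcyclopentyl)deca-2,6-dienoate, via lithium enolate 7 (not isolated)
Conditions: LiN(iPr)2, THF, −78 °C; then 6, DMPU, −78 to −20 °C
Reagents that add atoms: none
Why: The ketone can enolise only on its methyl side, and the kinetic lithium enolate 7 should be alkylated by the reactive primary allylic bromide (SN2) faster than it attacks the conjugated ester, joining future C6 to C7.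

Step 5
Reactants: 8 methyl (2E,6E)-3,7-dimethyl-10-oxo-10-(1,2,2-trimethylcyclopentyl)deca-2,6-dienoate
Product: 9 methyl (2E,6E,10S)-10-hydroxy-3,7-dimethyl-10-(1,2,2-trimethylcyclopentyl)deca-2,6-dienoate (both epimers at the ring quaternary carbon)
Conditions: (R)-2-methyl-CBS-oxazaborolidine (20 mol%), catecholborane, toluene, −40 °C; then MeOH
Reagents that add atoms: none
Why: In the Corey–Bakshi–Shibata reduction the catalyst distinguishes the tertiary-alkyl flank (large) from the primary-alkyl flank (small), so the R catalyst should set the S carbinol by reagent control in both ring epimers, while catecholborane spares the alkenes and the ester.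

Step 6
Reactants: 9 methyl (2E,6E,10S)-10-hydroxy-3,7-dimethyl-10-(1,2,2-trimethylcyclopentyl)deca-2,6-dienoate
Product: 11 methyl (2E)-3-methyl-5-[(1S,4aS,8aS)-2,5,5,8a-tetramethyl-1,4,4a,5,6,7,8,8a-octahydronaphthalen-1-yl]pent-2-enoate, via secondary triflate 10 (not isolated)
Conditions: Tf2O, 2,6-di-tert-butyl-4-methylpyridine, CH2Cl2, −78 to −20 °C; chromatography on AgNO3-impregnated silica
Reagents that add atoms: none
Why: O-triflation gives the secondary triflate 10, which ionises at low temperature while the ring bond to the CMe2 carbon (future C4) migrates antiperiplanar to the departing triflate from the quaternary carbon (future C10) to the carbinol carbon (future C5), so that the cyclopentane becomes ring A and a tertiary 1-methylcyclohexyl cation appears at C10; this cation is captured by C9 of the 6E alkene and the resulting C8 cation loses the axial C7 proton. The closest known reactions are the solvolytic Wagner–Meerwein ring enlargement of 1-alkylcyclopentylcarbinyl sulfonates and the cation–olefin cyclisation of monocyclic terpenoid cations, here run in tandem. Ring A is closed by a 1,2-alkyl shift (five to six ring atoms) and ring B by a 6-endo-trig cation–olefin closure through a chair-like transition state with the C5 tether equatorial. C5 is set by inversion at the S carbinol carbon, C10 by closure trans to the C5 tether in that chair (methyl axial) and C9 by the E geometry of the alkene, which places the side chain equatorial; the ring quaternary centre of 9 is destroyed, so both epimers converge. The step needs migration of the CMe2 carbon in preference to the ring CH2 and the methyl group, which its higher substitution and the relief of the congested quaternary–quaternary bond should secure, and it needs the chain terminus to stay out, which the electron-poor conjugated ester and the buffered aprotic medium should secure. The 7-ene is expected to predominate over its 8(17)- and 8-ene isomers, which would be removed on the AgNO3-impregnated silica.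

Step 7
Reactants: 11 methyl (2E)-3-methyl-5-[(1S,4aS,8aS)-2,5,5,8a-tetramethyl-1,4,4a,5,6,7,8,8a-octahydronaphthalen-1-yl]pent-2-enoate
Product: 12 (2E)-3-methyl-5-[(1S,4aS,8aS)-2,5,5,8a-tetramethyl-1,4,4a,5,6,7,8,8a-octahydronaphthalen-1-yl]pent-2-en-1-ol
Conditions: iBu2AlH, CH2Cl2, −78 to 0 °C; aqueous potassium sodium tartrate
Reagents that add atoms: none
Why: iBu2AlH reduces the conjugated ester in 1,2-fashion to the primary allylic alcohol with retention of the 13E geometry and leaves the ring alkene untouched.

Step 8
Reactants: 12 (2E)-3-methyl-5-[(1S,4aS,8aS)-2,5,5,8a-tetramethyl-1,4,4a,5,6,7,8,8a-octahydronaphthalen-1-yl]pent-2-en-1-ol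
Product: 13 3-{[(2E)-3-methyl-5-[(1S,4aS,8aS)-2,5,5,8a-tetramethyl-1,4,4a,5,6,7,8,8a-octahydronaphthalen-1-yl]pent-2-en-1-yl]oxy}-3-oxopropanoic acid
Conditions: Meldrum's acid, toluene, 90 °C
Reagents that add atoms: Meldrum's acid (2,2-dimethyl-1,3-dioxane-4,6-dione), CC1(C)OC(=O)CC(=O)O1
Why: Ring-opening acylation of the primary alcohol by Meldrum's acid with loss of acetone should give the malonic half ester directly, without a coupling agent or protecting group and below the temperature of decarboxylation.

Compound list
1 | 1-(2-methylcyclopent-1-en-1-yl)ethan-1-one | CC(=O)C1=C(C)CCC1 | starting material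
2 | lithium 1-(2,2-dimethylcyclopentylidene)ethan-1-olate | [Li+].CC([O-])=C1CCCC1(C)C | intermediate
3 | racemic 1-(1,2,2-trimethylcyclopentyl)ethan-1-one | CC(=O)C1(C)CCCC1(C)C | intermediate
4 | methyl (2E)-3,7-dimethylocta-2,6-dienoate (methyl geranate) | COC(=O)/C=C(C)/CCC=C(C)C | starting material
5 | methyl (2E,6E)-8-hydroxy-3,7-dimethylocta-2,6-dienoate | COC(=O)/C=C(C)/CC/C=C(C)/CO | intermediate
6 | methyl (2E,6E)-8-bromo-3,7-dimethylocta-2,6-dienoate | COC(=O)/C=C(C)/CC/C=C(C)/CBr | intermediate
7 | lithium 1-(1,2,2-trimethylcyclopentyl)ethen-1-olate | [Li+].C=C([O-])C1(C)CCCC1(C)C | intermediate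
8 | methyl (2E,6E)-3,7-dimethyl-10-oxo-10-(1,2,2-trimethylcyclopentyl)deca-2,6-dienoate (racemic at the ring quaternary carbon) | COC(=O)/C=C(C)/CC/C=C(C)/CCC(=O)C1(C)CCCC1(C)C | intermediate
9 | methyl (2E,6E,10S)-10-hydroxy-3,7-dimethyl-10-(1,2,2-trimethylcyclopentyl)deca-2,6-dienoate (both epimers at the ring quaternary carbon) | COC(=O)/C=C(C)/CC/C=C(C)/CC[C@H](O)C1(C)CCCC1(C)C | intermediate
10 | methyl (2E,6E,10S)-3,7-dimethyl-10-(trifluoromethanesulfonyloxy)-10-(1,2,2-trimethylcyclopentyl)deca-2,6-dienoate (both ring epimers) | COC(=O)/C=C(C)/CC/C=C(C)/CC[C@H](OS(=O)(=O)C(F)(F)F)C1(C)CCCC1(C)C | intermediate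
11 | methyl (2E)-3-methyl-5-[(1S,4aS,8aS)-2,5,5,8a-tetramethyl-1,4,4a,5,6,7,8,8a-octahydronaphthalen-1-yl]pent-2-enoate (methyl labda-7,13E-dien-15-oate) | CC1=CC[C@H]2C(C)(C)CCC[C@]2(C)[C@H]1CC/C(C)=C/C(=O)OC | intermediate
12 | (2E)-3-methyl-5-[(1S,4aS,8aS)-2,5,5,8a-tetramethyl-1,4,4a,5,6,7,8,8a-octahydronaphthalen-1-yl]pent-2-en-1-ol (labda-7,13E-dien-15-ol) | CC1=CC[C@H]2C(C)(C)CCC[C@]2(C)[C@H]1CC/C(C)=C/CO | intermediate
13 | 3-{[(2E)-3-methyl-5-[(1S,4aS,8aS)-2,5,5,8a-tetramethyl-1,4,4a,5,6,7,8,8a-octahydronaphthalen-1-yl]pent-2-en-1-yl]oxy}-3-oxopropanoic acid | CC1=CC[C@H]2C(C)(C)CCC[C@]2(C)[C@H]1CC/C(C)=C/COC(=O)CC(=O)O | target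

Total step count: 8
Longest linear sequence: 7 steps (4 → 5 → 6 → 8 → 9 → 11 → 12 → 13, steps 2 to 8)

Steps most likely to fail

Step 6. The triflate may ionise with migration of the methyl group or the ring CH2 instead of the CMe2 carbon. It may also leak through a free secondary cation, with erosion of enantiomeric purity, or the C8 cation may lose a proton unselectively. The fallback separates ring expansion from ring B closure. Setting out from 9, MsCl and Et3N in CH2Cl2 at 0 °C would give the isolable methyl (2E,6E,10S)-10-(methanesulfonyloxy)-3,7-dimethyl-10-(1,2,2-trimethylcyclopentyl)deca-2,6-dienoate F1. Its solvolysis in aqueous acetone buffered with CaCO3 at 50 °C, where water should capture the ring-expanded cation before the alkene can, should give the tertiary alcohol methyl (2E,6E)-9-[(1S)-2-hydroxy-2,6,6-trimethylcyclohexyl]-3,7-dimethylnona-2,6-dienoate F2. The sense and fidelity of the shift can be checked on F2. SnCl4 in CH2Cl2 at −78 °C would then ionise the tertiary alcohol and close ring B in a separate, conventional cation–olefin cyclisation, coming back to the route at 11.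

Step 1. The twisted tetrasubstituted enone may add the cuprate sluggishly, and the hindered enolate may be protonated or O-alkylated instead of C-methylated next to the new CMe2 carbon. The fallback builds the ring methyl group by cyclopropanation and ring opening instead of enolate alkylation. Setting out from 1, Me2CuLi with Me3SiCl in THF at −78 °C would give the silyl enol ether [1-(2,2-dimethylcyclopentylidene)ethoxy]trimethylsilane F3. Simmons–Smith cyclopropanation (Et2Zn, CH2I2, CH2Cl2, 0 °C) would give trimethyl[(1,4,4-trimethylspiro[2.4]heptan-1-yl)oxy]silane F4. NaOH in MeOH would open the siloxycyclopropane at the bond between its CH2 group and the oxygen-bearing carbon, turning the CH2 group into the ring methyl group and coming back to the route at 3.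

Step 5. The catalyst may discriminate poorly between the faces of a ketone flanked by a racemic, very hindered quaternary carbon, and slow reduction would let uncatalysed reduction or hydroboration of the chain alkenes compete. The fallback replaces catalytic borane delivery by stoichiometric reagent control. Setting out from 8, (−)-B-chlorodiisopinocampheylborane (neat, rt, then diethanolamine) transfers hydride within the reagent through a six-membered transition state. It does not hydroborate alkenes and is known to give the S carbinol from tert-alkyl ketones, so it comes back to the route at 9 without any new compound.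

Further compounds
F1 | step 6 | methyl (2E,6E,10S)-10-(methanesulfonyloxy)-3,7-dimethyl-10-(1,2,2-trimethylcyclopentyl)deca-2,6-dienoate | COC(=O)/C=C(C)/CC/C=C(C)/CC[C@H](OS(C)(=O)=O)C1(C)CCCC1(C)C
F2 | step 6 | methyl (2E,6E)-9-[(1S)-2-hydroxy-2,6,6-trimethylcyclohexyl]-3,7-dimethylnona-2,6-dienoate | COC(=O)/C=C(C)/CC/C=C(C)/CC[C@@H]1C(C)(O)CCCC1(C)C
F3 | step 1 | [1-(2,2-dimethylcyclopentylidene)ethoxy]trimethylsilane | CC(O[Si](C)(C)C)=C1CCCC1(C)C
F4 | step 1 | trimethyl[(1,4,4-trimethylspiro[2.4]heptan-1-yl)oxy]silane | CC1(O[Si](C)(C)C)CC12CCCC2(C)C
F0 | step 5 | none | none
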